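The cyclohexenone ring is cut at C1–C2 and C3–C4 (C1 ketone carbon, C2 carrying the propanoic acid, C3 the trimethylcyclohexyl ring, C6 the formyloxymethyl group). This reads the tetrasubstituted C2=C3 alkene as an internal alkyne and the C4–C5–C6–C1(=O) arc as a strained, enantiopure 2-substituted cyclobutanone. A single nickel-catalysed insertion of the alkyne into the unsubstituted acyl–CH2 bond of the four-membered ketone forms both bonds and closes the six-membered ring with all three stereocentres already installed. The precursors are a tert-butyl (R)-2-methylbut-3-ynoate bearing the (S)-quaternary cyclohexyl group and (S)-2-(PMB-oxymethyl)cyclobutanone.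

Key step: step 13

Remarks on the chemistry (assumptions):
- The 2-methylalk-3-ynoate centre of 15 epimerises and isomerises to the allenoate under base, so it is made by SN2 opening of an epoxide and afterwards meets only neutral or acidic media; substitution of an α-sulfonyloxy propanoate by an alkynylcopper or alkali acetylide was judged unsafe for this reason.
- 4-Methoxybenzyl chloromethyl ether (step 11) is taken as a reagent prepared beforehand from 4-methoxybenzyl methylthiomethyl ether and SO2Cl2; the excess of alkyne 8 used in step 7 is recovered.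
- Conjugate bases formed by deprotonating a numbered compound (alkoxides, the lithium acetylide of 8, the azaenolate of 17) are not numbered separately.

Step 1
Reactants: 1 isophorone
Product: 2 (1S)-3,5,5-trimethylcyclohex-2-en-1-ol
Conditions: (R)-Me-CBS oxazaborolidine (15 mol%), BH3·SMe2 (0.7 equiv), THF, −20 °C, slow addition of 1; MeOH quench
Reagents that add atoms: none
Why: Corey–Bakshi–Shibata reduction: the (R)-oxazaborolidine–borane complex binds the carbonyl with the alkenyl arm acting as the larger group and delivers hydride to one face (1,2-reduction), which should set C1 as (S).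

Step 2
Reactants: 2 (1S)-3,5,5-trimethylcyclohex-2-en-1-ol
Product: 3 tributyl({[(1S)-3,5,5-trimethylcyclohex-2-en-1-yl]oxy}methyl)stannane
Conditions: KH (1.3 equiv), THF, 0 °C; Bu3SnCH2I (1.2 equiv), 0 °C → rt
Reagents that add atoms: (iodomethyl)tributylstannane, CCCC[Sn](CCCC)(CCCC)CI
Why: Williamson etherification of the potassium alkoxide with a primary iodide; the carbinol centre is not touched.

Step 3
Reactants: 3 tributyl({[(1S)-3,5,5-trimethylcyclohex-2-en-1-yl]oxy}methyl)stannane
Product: 5 [(1R)-1,5,5-trimethylcyclohex-2-en-1-yl]methanol, via α-alkoxymethyllithium 4 (not isolated)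
Conditions: nBuLi (1.3 equiv), THF, −78 °C → −30 °C; H2O
Reagents that add atoms: none
Why: Wittig–Still [2,3]-sigmatropic rearrangement: tin–lithium exchange gives 4, whose carbanion is delivered suprafacially to C3 on the face that carried the C1–O bond, so the (S)-carbinol centre should be relayed into the (R)-quaternary centre while the alkene moves to C1=C2.

Step 4
Reactants: 5 [(1R)-1,5,5-trimethylcyclohex-2-en-1-yl]methanol
Product: 6 [(1S)-1,3,3-trimethylcyclohexyl]methanol
Conditions: H2 (1 atm), 10% Pd/C, EtOAc, rt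
Reagents that add atoms: none
Why: Heterogeneous catalytic hydrogenation of the cis-disubstituted ring alkene; the quaternary centre is untouched and only its descriptor changes to (S) through the CIP priorities.

Step 5
Reactants: 6 [(1S)-1,3,3-trimethylcyclohexyl]methanol
Product: 8 (1S)-1-ethynyl-1,3,3-trimethylcyclohexane, via aldehyde 7 (not isolated)
Conditions: Dess–Martin periodinane (1.3 equiv), CH2Cl2, 0 °C → rt; aqueous wash, solvent exchange to MeOH; MeC(O)C(N2)P(O)(OMe)2 (1.5 equiv), K2CO3 (2 equiv), MeOH, 0 °C → rt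
Reagents that add atoms: dimethyl (1-diazo-2-oxopropyl)phosphonate, COP(=O)(OC)C(=[N+]=[N-])C(C)=O
Why: Dess–Martin oxidation to the non-enolisable neopentyl aldehyde followed by Ohira–Bestmann (Seyferth–Gilbert) homologation, in which the diazomethylphosphonate anion adds to the aldehyde and the alkylidene carbene rearranges by 1,2-hydrogen shift; the volatile aldehyde is carried on crude.

Step 6
Reactants: 9 (E)-but-2-en-1-ol
Product: 10 [(2R,3R)-3-methyloxiran-2-yl]methanol
Conditions: Ti(OiPr)4 (5 mol%), D-(−)-diisopropyl tartrate (6 mol%), tBuOOH (2 equiv, anhydrous), 4 Å molecular sieves, CH2Cl2, −20 °C; non-aqueous work-up, distillation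
Reagents that add atoms: tert-butyl hydroperoxide, CC(C)(C)OO
Why: Sharpless asymmetric epoxidation: the titanium–D-tartrate complex binds the allylic alcohol and the hydroperoxide and transfers oxygen to the alkene face that gives the (2R,3R)-epoxide, the trans geometry of the alkene being retained.

Step 7
Reactants: 8 (1S)-1-ethynyl-1,3,3-trimethylcyclohexane; 10 [(2R,3R)-3-methyloxiran-2-yl]methanol
Product: 12 (2S,3R)-3-methyl-5-[(1S)-1,3,3-trimethylcyclohexyl]pent-4-yne-1,2-diol, via diethylalkynylalane 11 (not isolated)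
Conditions: 8 (2.2 equiv), nBuLi (2.1 equiv), toluene, 0 °C; Et2AlCl (2.1 equiv), 0 °C; 10 (1.0 equiv), 0 °C → rt; aqueous potassium sodium tartrate (KNaC4H4O6); excess 8 recovered
Reagents that add atoms: none
Why: Alkynylalane opening of a 2,3-epoxy alcohol: the aluminium alkoxide of 10 holds the oxirane oxygen on aluminium and a second alane delivers the alkynyl group to C3 in an SN2 process with inversion, which should set the methyl-bearing centre as (R) and leave the carbinol centre as it was.

Step 8
Reactants: 12 (2S,3R)-3-methyl-5-[(1S)-1,3,3-trimethylcyclohexyl]pent-4-yne-1,2-diol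
Product: 14 (2R)-2-methyl-4-[(1S)-1,3,3-trimethylcyclohexyl]but-3-ynoic acid, via ynal 13 (not isolated)
Conditions: NaIO4 (1.5 equiv), THF/pH 7 phosphate buffer, 0 °C; extraction; crude 13 at once with NaClO2 (3 equiv), NaH2PO4 (3 equiv), 2-methyl-2-butene (10 equiv), tBuOH/H2O, 0 °C
Reagents that add atoms: sodium chlorite, [Na+].[O-]Cl=O
Why: Periodate (Malaprade) glycol cleavage followed by Pinnick oxidation; both run between pH 4 and 7, so the enolisable α-centre of the β,γ-alkynyl aldehyde, which is never purified, should keep its (R) configuration.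

Step 9
Reactants: 14 (2R)-2-methyl-4-[(1S)-1,3,3-trimethylcyclohexyl]but-3-ynoic acid
Product: 15 tert-butyl (2R)-2-methyl-4-[(1S)-1,3,3-trimethylcyclohexyl]but-3-ynoate
Conditions: tBuOC(=NH)CCl3 (2.5 equiv), cyclohexane/CH2Cl2, rt
Reagents that add atoms: tert-butyl 2,2,2-trichloroacetimidate, CC(C)(C)OC(=N)C(Cl)(Cl)Cl
Why: Base-free esterification by tert-butyl cation transfer from the acid-protonated trichloroacetimidate, chosen because the α-centre tolerates acid but not base.

Step 10
Reactants: 16 cyclobutanone
Product: 17 (2S)-N-cyclobutylidene-2-(methoxymethyl)pyrrolidin-1-amine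
Conditions: SAMP (1.05 equiv), cyclohexane, 4 Å molecular sieves, rt → 50 °C
Reagents that add atoms: (S)-1-amino-2-(methoxymethyl)pyrrolidine (SAMP), COC[C@@H]1CCCN1N
Why: Condensation of the strained, electrophilic ketone with the hydrazine gives the Enders SAMP hydrazone.

Step 11
Reactants: 17 (2S)-N-cyclobutylidene-2-(methoxymethyl)pyrrolidin-1-amine
Product: 18 (2S)-2-(methoxymethyl)-N-[(2R)-2-{[(4-methoxybenzyl)oxy]methyl}cyclobutylidene]pyrrolidin-1-amine
Conditions: LiN(iPr)2 (1.1 equiv), THF, 0 °C; then −100 °C, 4-MeOC6H4CH2OCH2Cl (1.2 equiv), slow warming to rt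
Reagents that add atoms: 4-methoxybenzyl chloromethyl ether, COc1ccc(COCCl)cc1
Why: Enders SAMP-hydrazone α-alkylation: the lithium azaenolate is held rigid by chelation of lithium to the methoxymethyl arm and the electrophile should approach the face away from the pyrrolidine ring, which sets the new centre (R by CIP in the hydrazone, the arrangement that becomes S in the ketone).

Step 12
Reactants: 18 (2S)-2-(methoxymethyl)-N-[(2R)-2-{[(4-methoxybenzyl)oxy]methyl}cyclobutylidene]pyrrolidin-1-amine
Product: 19 (2S)-2-{[(4-methoxybenzyl)oxy]methyl}cyclobutan-1-one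
Conditions: saturated aqueous oxalic acid, Et2O, rt, vigorous stirring
Reagents that add atoms: water, O
Why: Two-phase acid hydrolysis of the hydrazone, a cleavage mild enough not to enolise the α-centre and leaving the PMB ether intact, with the auxiliary passing into the aqueous phase as its oxalate.

Step 13
Reactants: 15 tert-butyl (2R)-2-methyl-4-[(1S)-1,3,3-trimethylcyclohexyl]but-3-ynoate; 19 (2S)-2-{[(4-methoxybenzyl)oxy]methyl}cyclobutan-1-one
Product: 20 tert-butyl (2R)-2-[(5S)-5-{[(4-methoxybenzyl)oxy]methyl}-6-oxo-2-[(1S)-1,3,3-trimethylcyclohexyl]cyclohex-1-en-1-yl]propanoate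
Conditions: Ni(cod)2 (10 mol%), PCy3 (20 mol%), 19 (1.5 equiv), toluene, 100 °C, sealed vessel, argon
Reagents that add atoms: none
Why: Zerovalent nickel ligated by PCy3 couples the ketone C=O of 19 and the alkyne of 15 oxidatively to a spirocyclic oxanickelacyclopentene (C1–C2 bond), β-carbon elimination then breaks the strained C1–C4 bond to give a seven-membered nickelacycle, and C(sp2)–C(sp3) reductive elimination forms C3–C4 and returns zerovalent nickel. The closest known reaction is the nickel-catalysed intermolecular [4+2] ring expansion of cyclobutanones with internal alkynes, used here with a 2-substituted ketone and a tert-alkyl alkyne. The cyclohexenone ring is closed by that reductive elimination from the seven-membered metallacycle, a formal [4+2] annulation driven by release of four-membered-ring strain. No stereocentre is formed, and the three existing ones (the quaternary carbon, the ester α-carbon and the ketone α-carbon, which is not part of the cleaved bond) are spectators under neutral, base-free conditions. The step needs two regiochemical preferences: the alkyne carbon carrying the bulky trimethylcyclohexyl group must lie next to nickel so that the less hindered carbon bonds to the carbonyl, which the size difference between a quaternary and a secondary substituent secures, and the unsubstituted CH2 rather than the CH(CH2OPMB) carbon must migrate to nickel, which is favoured because it gives the less hindered primary alkylnickel and avoids a β-alkoxy alkylnickel.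

Step 14
Reactants: 20 tert-butyl (2R)-2-[(5S)-5-{[(4-methoxybenzyl)oxy]methyl}-6-oxo-2-[(1S)-1,3,3-trimethylcyclohexyl]cyclohex-1-en-1-yl]propanoate
Product: 21 tert-butyl (2R)-2-[(5S)-5-(hydroxymethyl)-6-oxo-2-[(1S)-1,3,3-trimethylcyclohexyl]cyclohex-1-en-1-yl]propanoate
Conditions: DDQ (1.3 equiv), CH2Cl2/pH 7 phosphate buffer (10:1), 0 °C → rt
Reagents that add atoms: none
Why: Oxidative cleavage of the 4-methoxybenzyl ether: DDQ abstracts hydride from the electron-rich benzylic position and water hydrolyses the oxocarbenium ion, under buffered neutral conditions that spare the ketone α-centre, the enone and the tert-butyl ester.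

Step 15
Reactants: 21 tert-butyl (2R)-2-[(5S)-5-(hydroxymethyl)-6-oxo-2-[(1S)-1,3,3-trimethylcyclohexyl]cyclohex-1-en-1-yl]propanoate
Product: 22 tert-butyl (2R)-2-[(5S)-5-[(formyloxy)methyl]-6-oxo-2-[(1S)-1,3,3-trimethylcyclohexyl]cyclohex-1-en-1-yl]propanoate
Conditions: AcOCHO (3 equiv, preformed from HCO2H and Ac2O at 55 °C), pyridine (3 equiv), CH2Cl2, 0 °C
Reagents that add atoms: acetic formic anhydride, CC(=O)OC=O
Why: O-Formylation by acyl transfer from the mixed anhydride, whose formyl carbonyl is the more electrophilic one, with a weak base at 0 °C so that neither retro-aldol cleavage nor β-elimination of the β-oxygenated ketone is provoked.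

Step 16
Reactants: 22 tert-butyl (2R)-2-[(5S)-5-[(formyloxy)methyl]-6-oxo-2-[(1S)-1,3,3-trimethylcyclohexyl]cyclohex-1-en-1-yl]propanoate
Product: 23 (2R)-2-[(5S)-5-[(formyloxy)methyl]-6-oxo-2-[(1S)-1,3,3-trimethylcyclohexyl]cyclohex-1-en-1-yl]propanoic acid
Conditions: CF3CO2H/CH2Cl2 (1:4), 0 °C → rt; evaporation with toluene
Reagents that add atoms: none
Why: Acidolysis of the tert-butyl ester (alkyl–oxygen cleavage with loss of 2-methylpropene), under anhydrous acid that leaves the primary formate and the three stereocentres unchanged and needs no aqueous or basic work-up.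

Compound list
1 | isophorone (3,5,5-trimethylcyclohex-2-en-1-one) | CC1=CC(=O)CC(C)(C)C1 | starting material
2 | (1S)-3,5,5-trimethylcyclohex-2-en-1-ol | O[C@@H]1C=C(C)CC(C)(C)C1 | intermediate
3 | tributyl({[(1S)-3,5,5-trimethylcyclohex-2-en-1-yl]oxy}methyl)stannane | CCCC[Sn](CCCC)(CCCC)CO[C@@H]1C=C(C)CC(C)(C)C1 | intermediate
4 | ({[(1S)-3,5,5-trimethylcyclohex-2-en-1-yl]oxy}methyl)lithium | [Li]CO[C@@H]1C=C(C)CC(C)(C)C1 | intermediate (not isolated)
5 | [(1R)-1,5,5-trimethylcyclohex-2-en-1-yl]methanol | OC[C@@]1(C)C=CCC(C)(C)C1 | intermediate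
6 | [(1S)-1,3,3-trimethylcyclohexyl]methanol | OC[C@@]1(C)CCCC(C)(C)C1 | intermediate
7 | (1S)-1,3,3-trimethylcyclohexane-1-carbaldehyde | O=C[C@@]1(C)CCCC(C)(C)C1 | intermediate (not isolated)
8 | (1S)-1-ethynyl-1,3,3-trimethylcyclohexane | C#C[C@@]1(C)CCCC(C)(C)C1 | intermediate
9 | (E)-but-2-en-1-ol | C/C=C/CO | starting material
10 | [(2R,3R)-3-methyloxiran-2-yl]methanol | C[C@H]1O[C@@H]1CO | intermediate
11 | diethyl{[(1S)-1,3,3-trimethylcyclohexyl]ethynyl}alane | CC[Al](CC)C#C[C@@]1(C)CCCC(C)(C)C1 | intermediate (not isolated)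
12 | (2S,3R)-3-methyl-5-[(1S)-1,3,3-trimethylcyclohexyl]pent-4-yne-1,2-diol | C[C@@H]([C@H](O)CO)C#C[C@@]1(C)CCCC(C)(C)C1 | intermediate
13 | (2R)-2-methyl-4-[(1S)-1,3,3-trimethylcyclohexyl]but-3-ynal | C[C@@H](C=O)C#C[C@@]1(C)CCCC(C)(C)C1 | intermediate (not isolated)
14 | (2R)-2-methyl-4-[(1S)-1,3,3-trimethylcyclohexyl]but-3-ynoic acid | C[C@@H](C(=O)O)C#C[C@@]1(C)CCCC(C)(C)C1 | intermediate
15 | tert-butyl (2R)-2-methyl-4-[(1S)-1,3,3-trimethylcyclohexyl]but-3-ynoate | C[C@@H](C(=O)OC(C)(C)C)C#C[C@@]1(C)CCCC(C)(C)C1 | intermediate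
16 | cyclobutanone | O=C1CCC1 | starting material
17 | (2S)-N-cyclobutylidene-2-(methoxymethyl)pyrrolidin-1-amine | COC[C@@H]1CCCN1N=C1CCC1 | intermediate
18 | (2S)-2-(methoxymethyl)-N-[(2R)-2-{[(4-methoxybenzyl)oxy]methyl}cyclobutylidene]pyrrolidin-1-amine | COC[C@@H]1CCCN1N=C1CC[C@H]1COCc1ccc(OC)cc1 | intermediate
19 | (2S)-2-{[(4-methoxybenzyl)oxy]methyl}cyclobutan-1-one | O=C1CC[C@H]1COCc1ccc(OC)cc1 | intermediate
20 | tert-butyl (2R)-2-[(5S)-5-{[(4-methoxybenzyl)oxy]methyl}-6-oxo-2-[(1S)-1,3,3-trimethylcyclohexyl]cyclohex-1-en-1-yl]propanoate | C[C@@H](C(=O)OC(C)(C)C)C1=C([C@@]2(C)CCCC(C)(C)C2)CC[C@@H](COCc3ccc(OC)cc3)C1=O | intermediate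
21 | tert-butyl (2R)-2-[(5S)-5-(hydroxymethyl)-6-oxo-2-[(1S)-1,3,3-trimethylcyclohexyl]cyclohex-1-en-1-yl]propanoate | C[C@@H](C(=O)OC(C)(C)C)C1=C([C@@]2(C)CCCC(C)(C)C2)CC[C@@H](CO)C1=O | intermediate
22 | tert-butyl (2R)-2-[(5S)-5-[(formyloxy)methyl]-6-oxo-2-[(1S)-1,3,3-trimethylcyclohexyl]cyclohex-1-en-1-yl]propanoate | C[C@@H](C(=O)OC(C)(C)C)C1=C([C@@]2(C)CCCC(C)(C)C2)CC[C@@H](COC=O)C1=O | intermediate
23 | (2R)-2-[(5S)-5-[(formyloxy)methyl]-6-oxo-2-[(1S)-1,3,3-trimethylcyclohexyl]cyclohex-1-en-1-yl]propanoic acid | C[C@@H](C(=O)O)C1=C([C@@]2(C)CCCC(C)(C)C2)CC[C@@H](COC=O)C1=O | target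

Total step count: 16 (steps 3, 5, 7 and 8 each pass through one non-isolated intermediate).
Longest linear sequence: 12 steps (steps 1–5, 7–9, 13–16).

Steps most likely to fail

1. Step 13 (nickel-catalysed insertion). What may go wrong: β-carbon elimination on the substituted side of the four-membered ring, followed by loss of the PMB-oxide, or epimerisation of the ketone α-centre during heating, so that the enone forms as a regio- or stereoisomeric mixture. Fallback, setting out from 15 and 16 and returning at 21: the same nickel catalysis (Ni(cod)2, PCy3, toluene, 100 °C) is run with the symmetrical parent ketone 16, for which neither ring-bond selectivity nor an α-centre is at stake, and should give tert-butyl (2R)-2-{6-oxo-2-[(1S)-1,3,3-trimethylcyclohexyl]cyclohex-1-en-1-yl}propanoate F1. Kinetic deprotonation of the CH2 group next to the ketone (C6 of the enone numbering) with LiN(iPr)2 in the presence of Me3SiCl (THF, −78 °C) should give the cross-conjugated silyl dienol ether tert-butyl (2R)-2-{6-[(trimethylsilyl)oxy]-2-[(1S)-1,3,3-trimethylcyclohexyl]cyclohexa-1,5-dien-1-yl}propanoate F2. A catalytic enantioselective hydroxymethylation of this silicon enolate (aqueous formaldehyde, Sc(OTf)3 with a chiral 2,2'-bipyridine diol ligand, the ligand antipode being chosen to deliver the (5S) centre, DME/H2O, −20 °C; a Mukaiyama-type aldol addition) then installs the CH2OH group under catalyst control and leads directly to 21, so that 19, 20 and the PMB removal are bypassed.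

2. Step 3 (Wittig–Still rearrangement). What may go wrong: the organolithium may be protonated or undergo a 1,2-shift instead of the 2,3-shift, because the axial methyl group at C5 crowds the face of C3 that has to receive the CH2 group. Fallback, setting out from 2 and returning at 8: a thermal Johnson–Claisen rearrangement of 2 (MeC(OEt)3, catalytic propionic acid, 140 °C), a concerted [3,3] shift with the same suprafacial chirality transfer and no competing anionic pathway, should give ethyl 2-[(1S)-1,5,5-trimethylcyclohex-2-en-1-yl]acetate F3. Hydrogenation (H2, 10% Pd/C, EtOAc) gives ethyl 2-[(1S)-1,3,3-trimethylcyclohexyl]acetate F4, and iBu2AlH (CH2Cl2, −78 °C) gives 2-[(1S)-1,3,3-trimethylcyclohexyl]acetaldehyde F5. Nonafluorobutanesulfonyl fluoride and a phosphazene base (P2-Et, DMF, rt) convert this aldehyde, through 2-[(1S)-1,3,3-trimethylcyclohexyl]ethenyl nonafluorobutane-1-sulfonate F6 formed and eliminated in the same flask, into alkyne 8 with the same carbon count.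

3. Step 1 (CBS reduction). What may go wrong: insufficient discrimination between the alkenyl arm and the neopentyl-type CH2 arm of the ketone, giving alcohol of low enantiomeric purity whose minor enantiomer would later travel as hard-to-separate diastereomers. Fallback, setting out from 1 and returning at 2: Luche reduction (NaBH4, CeCl3·7H2O, MeOH, 0 °C) gives racemic 3,5,5-trimethylcyclohex-2-en-1-ol F7; acylation with (1S)-(−)-camphanic chloride (pyridine, DMAP, CH2Cl2) gives two diastereomeric esters, from which (1S)-3,5,5-trimethylcyclohex-2-en-1-yl (1S,4R)-camphanate F8 is separated by crystallisation or chromatography; LiOH in THF/H2O then releases 2.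

Further compounds
F1 | step 13 | tert-butyl (2R)-2-{6-oxo-2-[(1S)-1,3,3-trimethylcyclohexyl]cyclohex-1-en-1-yl}propanoate | C[C@@H](C(=O)OC(C)(C)C)C1=C([C@@]2(C)CCCC(C)(C)C2)CCCC1=O
F2 | step 13 | tert-butyl (2R)-2-{6-[(trimethylsilyl)oxy]-2-[(1S)-1,3,3-trimethylcyclohexyl]cyclohexa-1,5-dien-1-yl}propanoate | C[C@@H](C(=O)OC(C)(C)C)C1=C([C@@]2(C)CCCC(C)(C)C2)CCC=C1O[Si](C)(C)C
F3 | step 3 | ethyl 2-[(1S)-1,5,5-trimethylcyclohex-2-en-1-yl]acetate | CCOC(=O)C[C@@]1(C)C=CCC(C)(C)C1
F4 | step 3 | ethyl 2-[(1S)-1,3,3-trimethylcyclohexyl]acetate | CCOC(=O)C[C@@]1(C)CCCC(C)(C)C1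
F5 | step 3 | 2-[(1S)-1,3,3-trimethylcyclohexyl]acetaldehyde | O=CC[C@@]1(C)CCCC(C)(C)C1
F6 | step 3 | 2-[(1S)-1,3,3-trimethylcyclohexyl]ethenyl nonafluorobutane-1-sulfonate (E/Z mixture) | O=S(=O)(OC=C[C@@]1(C)CCCC(C)(C)C1)C(F)(F)C(F)(F)C(F)(F)C(F)(F)F
F7 | step 1 | rac-3,5,5-trimethylcyclohex-2-en-1-ol | CC1=CC(O)CC(C)(C)C1
F8 | step 1 | (1S)-3,5,5-trimethylcyclohex-2-en-1-yl (1S,4R)-4,7,7-trimethyl-3-oxo-2-oxabicyclo[2.2.1]heptane-1-carboxylate | CC1=C[C@@H](OC(=O)[C@@]23CC[C@@](C)(C(=O)O2)C3(C)C)CC(C)(C)C1
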